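## Retrosynthetic overview

1. Target ⇒ terminal alkyne (Markovnikov hydration) ⇒ dienal + butynol‑derived allenylstannane (SE2′ addition); dienal ⇒ lactone vinyl iodide + acrolein (Heck).
2. γ‑Lactone (the only ring, closed once, after C3 and C4 are set) ⇒ allylic‑transposition lactonisation of a bis‑allylic alcohol acid ⇒ alkenylzinc (from (S)‑3‑bromo‑2‑methylpropan‑1‑ol) + enal acid (cross‑metathesis with methacrolein).
3. Key bond C3–C4 with both stereocentres ⇒ Ireland–Claisen [3,3] rearrangement of the (S,E)‑pent‑3‑en‑2‑yl ester of (E)‑4‑iodopent‑3‑enoic acid (1,3‑chirality transfer from the carbinol).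
4. All chirality comes from (S)‑but‑3‑yn‑2‑ol (C3, C4 and through them C5; C5′, C6′) and (S)‑3‑bromo‑2‑methylpropan‑1‑ol (C10).

Assumption: (S)‑but‑3‑yn‑2‑ol and (S)‑3‑bromo‑2‑methylpropan‑1‑ol are taken as inexpensive commercial enantiopure building blocks; pent‑3‑yn‑1‑ol, methacrolein and acrolein are commercial.

Locants used below: lactone O1, C2–C5; C6–C14 = dienyl chain on C5; C1′–C8′ = hydroxy‑ketone chain on C3.

## Route

Step 1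
Reactants: 1 pent‑3‑yn‑1‑ol
Product: 2 tert‑butyl(dimethyl)(pent‑3‑yn‑1‑yloxy)silane
Conditions: TBSCl, imidazole, DMF, rt
Reagents that add atoms: tert‑butyl(chloro)dimethylsilane, CC(C)(C)[Si](C)(C)Cl
Why: O‑silylation; the silyl ether prevents alkoxide‑directed (proximal) hydrozirconation in the next step.

Step 2
Reactants: 2 tert‑butyl(dimethyl)(pent‑3‑yn‑1‑yloxy)silane
Product: 4 tert‑butyl{[(3E)‑4‑iodopent‑3‑en‑1‑yl]oxy}dimethylsilane, via alkenylzirconocene 3 (not isolated)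
Conditions: Cp2Zr(H)Cl (2 equiv), THF, rt to 45 °C; then I2, 0 °C
Reagents that add atoms: iodine, II
Why: Hydrozirconation–iodination: syn H–Zr addition, equilibrated to Zr on the less hindered methyl‑bearing carbon, then iodinolysis with retention gives the (E)‑2‑iodoalkene.

Step 3
Reactants: 4 tert‑butyl{[(3E)‑4‑iodopent‑3‑en‑1‑yl]oxy}dimethylsilane
Product: 5 (3E)‑4‑iodopent‑3‑enoic acid
Conditions: CrO3, H2SO4, H2O, acetone, 0 °C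
Reagents that add atoms: water, O
Why: Jones oxidation: the acidic chromic acid cleaves the primary silyl ether and oxidises the alcohol via the aldehyde hydrate to the acid without moving the β,γ‑double bond.

Step 4
Reactants: 6 (2S)‑but‑3‑yn‑2‑ol
Product: 7 (2S)‑pent‑3‑yn‑2‑ol
Conditions: n‑BuLi (2.1 equiv), THF, −78 °C; MeI (1.0 equiv), DMPU, −78 to 0 °C; H2O
Reagents that add atoms: iodomethane, CI
Why: C‑alkylation of the lithium alkoxide/acetylide dianion at the acetylide carbon; the stereocentre is not touched.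

Step 5
Reactants: 7 (2S)‑pent‑3‑yn‑2‑ol
Product: 8 (2S,3E)‑pent‑3‑en‑2‑ol
Conditions: LiAlH4, THF, reflux; H2O/NaOH work‑up
Reagents that add atoms: none
Why: Hydroxyl‑directed trans‑hydroalumination of the propargylic alcohol gives the (E)‑allylic alcohol with the carbinol configuration unchanged.

Step 6
Reactants: 5 (3E)‑4‑iodopent‑3‑enoic acid and 8 (2S,3E)‑pent‑3‑en‑2‑ol
Product: 9 (2S,3E)‑pent‑3‑en‑2‑yl (3E)‑4‑iodopent‑3‑enoate
Conditions: DCC, DMAP (5 mol %), CH2Cl2, 0 °C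
Reagents that add atoms: none
Why: Steglich esterification (acyl transfer, retention at the carbinol); low temperature and catalytic DMAP keep the β,γ‑alkene out of conjugation.

Step 7
Reactants: 9 (2S,3E)‑pent‑3‑en‑2‑yl (3E)‑4‑iodopent‑3‑enoate
Product: 12 (2R,3R,4E)‑2‑[(1E)‑2‑iodoprop‑1‑en‑1‑yl]‑3‑methylhex‑4‑enoic acid, via silyl ketene acetal 10 (not isolated), via trimethylsilyl ester 11 (not isolated)
Conditions: LiN(iPr)2, THF–DMPU (4:1), −78 °C; Me3SiCl; −78 °C to rt; 1 M HCl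
Reagents that add atoms: none
Why: Ireland–Claisen [3,3]‑sigmatropic rearrangement: a chair transition state with the carbinol methyl equatorial, the (E)‑alkene, and the ketene acetal whose alkenyl group is trans to the allylic oxygen (DMPU conditions) transfers the (S)‑carbinol chirality to C3 and C4 and gives the 2,3‑syn acid, which is the 3,4‑trans pattern of the lactone.

Step 8
Reactants: 12 (2R,3R,4E)‑2‑[(1E)‑2‑iodoprop‑1‑en‑1‑yl]‑3‑methylhex‑4‑enoic acid and 13 methacrolein (2‑methylprop‑2‑enal)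
Product: 14 (2R,3R,4E)‑2‑[(1E)‑2‑iodoprop‑1‑en‑1‑yl]‑3,5‑dimethyl‑6‑oxohex‑4‑enoic acid
Conditions: 13 (10 equiv), second‑generation Hoveyda–Grubbs catalyst RuCl2(H2IMes)(=CH‑C6H4‑2‑OiPr) (5 mol %), CH2Cl2, 40 °C
Reagents that add atoms: none
Why: Olefin cross‑metathesis of the propenyl group with excess methacrolein gives the (E)‑trisubstituted enal (propene lost); the iodoalkene is inert and C4 is never α to a carbonyl.

Step 9
Reactants: 15 (2S)‑3‑bromo‑2‑methylpropan‑1‑ol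
Product: 16 (2R)‑2‑methylhexan‑1‑ol
Conditions: n‑PrMgCl (3 equiv), Li2CuCl4 (3 mol %), THF, −78 to 0 °C; H2O
Reagents that add atoms: propylmagnesium chloride, CCC[Mg]Cl
Why: Copper‑catalysed (Kochi) sp3–sp3 coupling of the primary bromide after the first Grignard equivalent deprotonates OH; the stereocentre is untouched (S to R is a priority change only).

Step 10
Reactants: 16 (2R)‑2‑methylhexan‑1‑ol
Product: 17 (2R)‑2‑methylhexanal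
Conditions: Dess–Martin periodinane, CH2Cl2, 0 °C; used at once
Reagents that add atoms: none
Why: Dess–Martin oxidation under near‑neutral conditions gives the α‑branched aldehyde without epimerisation.

Step 11
Reactants: 17 (2R)‑2‑methylhexanal
Product: 18 (3R)‑3‑methylhept‑1‑yne
Conditions: dimethyl (1‑diazo‑2‑oxopropyl)phosphonate, K2CO3, MeOH, 0 °C to rt
Reagents that add atoms: dimethyl (1‑diazo‑2‑oxopropyl)phosphonate, COP(=O)(OC)C(=[N+]=[N-])C(C)=O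
Why: Ohira–Bestmann (Seyferth–Gilbert) homologation: the diazoalkene loses N2 and the carbene undergoes 1,2‑H shift to the terminal alkyne; mild carbonate at 0 °C preserves the stereocentre.

Step 12
Reactants: 18 (3R)‑3‑methylhept‑1‑yne and 14 (2R,3R,4E)‑2‑[(1E)‑2‑iodoprop‑1‑en‑1‑yl]‑3,5‑dimethyl‑6‑oxohex‑4‑enoic acid
Product: 22 (3R,4S,5S)‑3‑[(1E)‑2‑iodoprop‑1‑en‑1‑yl]‑4‑methyl‑5‑[(2E,4E,6R)‑6‑methyldeca‑2,4‑dien‑2‑yl]oxolan‑2‑one, via alkenylzirconocene 19 (not isolated), via alkenylzinc 20 (not isolated), via dienol acid 21 (not isolated)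
Conditions: Cp2Zr(H)Cl, CH2Cl2, rt; Me2Zn, −65 °C; 14 (pre‑treated with 1 equiv Me2Zn), −65 to 0 °C; 1 M HCl; organic phase + CSA (10 mol %), 0 °C to rt
Reagents that add atoms: none
Why: Hydrozirconation and Zr‑to‑Zn transmetalation give an (E)‑alkenylzinc that adds 1,2 to the enal; the doubly allylic alcohol then ionises under acid and the carboxyl group closes the γ‑lactone with allylic transposition (intramolecular SN1′), with C4–H eclipsing the C6 methyl (A(1,3) strain) so that oxygen adds anti to the C4 methyl (4,5‑trans) and the (E)‑C6=C7 bond forms.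

Step 13
Reactants: 22 (3R,4S,5S)‑3‑[(1E)‑2‑iodoprop‑1‑en‑1‑yl]‑4‑methyl‑5‑[(2E,4E,6R)‑6‑methyldeca‑2,4‑dien‑2‑yl]oxolan‑2‑one and 23 acrolein (prop‑2‑enal)
Product: 24 (2E,4E)‑4‑methyl‑5‑{(3S,4S,5S)‑4‑methyl‑5‑[(2E,4E,6R)‑6‑methyldeca‑2,4‑dien‑2‑yl]‑2‑oxooxolan‑3‑yl}penta‑2,4‑dienal
Conditions: 23 (5 equiv), Pd(OAc)2 (5 mol %), Bu4NCl, NaHCO3, DMF, rt
Reagents that add atoms: none
Why: Heck reaction under ligand‑free Jeffery conditions: oxidative addition with retention of the iodoalkene geometry, syn insertion and β‑hydride elimination give the (E,E)‑dienal; the weak base leaves C3 alone.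

Step 14
Reactants: 6 (2S)‑but‑3‑yn‑2‑ol
Product: 25 (2S)‑but‑3‑yn‑2‑yl methanesulfonate
Conditions: MsCl, Et3N, CH2Cl2, −78 °C
Reagents that add atoms: methanesulfonyl chloride, CS(=O)(=O)Cl
Why: O‑sulfonylation with retention activates the propargylic position.

Step 15
Reactants: 25 (2S)‑but‑3‑yn‑2‑yl methanesulfonate
Product: 26 (M)‑buta‑1,2‑dien‑1‑yl(tributyl)stannane [(aR)]
Conditions: Bu3SnH, LiN(iPr)2, THF, 0 °C; CuBr·SMe2, −78 °C; then 25, −78 °C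
Reagents that add atoms: tributylstannane, CCCC[SnH](CCCC)CCCC
Why: Anti SN2′ displacement of the propargylic mesylate by the stannylcuprate (Marshall allenylstannane synthesis) converts the carbinol centre into defined axial chirality.

Step 16
Reactants: 24 (2E,4E)‑4‑methyl‑5‑{(3S,4S,5S)‑4‑methyl‑5‑[(2E,4E,6R)‑6‑methyldeca‑2,4‑dien‑2‑yl]‑2‑oxooxolan‑3‑yl}penta‑2,4‑dienal and 26 (M)‑buta‑1,2‑dien‑1‑yl(tributyl)stannane
Product: 27 (3S,4S,5S)‑3‑[(1E,3E,5S,6S)‑5‑hydroxy‑2,6‑dimethylocta‑1,3‑dien‑7‑yn‑1‑yl]‑4‑methyl‑5‑[(2E,4E,6R)‑6‑methyldeca‑2,4‑dien‑2‑yl]oxolan‑2‑one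
Conditions: BF3·OEt2, CH2Cl2, −78 °C; H2O
Reagents that add atoms: none
Why: Marshall SE2′ addition: anti attack on the allene returns the butynol carbon as C6′ (two anti steps, net retention), and the open antiperiplanar transition state of the BF3‑complexed aldehyde gives the 5′,6′‑syn alcohol.

Step 17
Reactants: 27 (3S,4S,5S)‑3‑[(1E,3E,5S,6S)‑5‑hydroxy‑2,6‑dimethylocta‑1,3‑dien‑7‑yn‑1‑yl]‑4‑methyl‑5‑[(2E,4E,6R)‑6‑methyldeca‑2,4‑dien‑2‑yl]oxolan‑2‑one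
Product: 28 (3S,4S,5S)‑3‑[(1E,3E,5S,6R)‑5‑hydroxy‑2,6‑dimethyl‑7‑oxoocta‑1,3‑dien‑1‑yl]‑4‑methyl‑5‑[(2E,4E,6R)‑6‑methyldeca‑2,4‑dien‑2‑yl]oxolan‑2‑one
Conditions: Ph3PAuNTf2 (2 mol %), H2O (10 equiv), 1,4‑dioxane, rt
Reagents that add atoms: water, O
Why: Gold‑catalysed Markovnikov hydration of the terminal alkyne gives the methyl ketone via the enol toward C8′; no stereocentre is touched (C6′ changes from S to R only because the new carbonyl outranks C5′).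

## Compound list

1 | pent‑3‑yn‑1‑ol | CC#CCCO | starting material
2 | tert‑butyl(dimethyl)(pent‑3‑yn‑1‑yloxy)silane | CC#CCCO[Si](C)(C)C(C)(C)C | intermediate
3 | chlorobis(cyclopentadienyl){(2E)‑5‑[(tert‑butyldimethylsilyl)oxy]pent‑2‑en‑2‑yl}zirconium | CC(C)(C)[Si](C)(C)OCC/C=C(\C)[Zr](Cl)(C1C=CC=C1)C1C=CC=C1 | intermediate (not isolated)
4 | tert‑butyl{[(3E)‑4‑iodopent‑3‑en‑1‑yl]oxy}dimethylsilane | CC(C)(C)[Si](C)(C)OCC/C=C(\C)I | intermediate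
5 | (3E)‑4‑iodopent‑3‑enoic acid | OC(=O)C/C=C(\C)I | intermediate
6 | (2S)‑but‑3‑yn‑2‑ol | C[C@H](O)C#C | starting material
7 | (2S)‑pent‑3‑yn‑2‑ol | C[C@H](O)C#CC | intermediate
8 | (2S,3E)‑pent‑3‑en‑2‑ol | C[C@H](O)/C=C/C | intermediate
9 | (2S,3E)‑pent‑3‑en‑2‑yl (3E)‑4‑iodopent‑3‑enoate | C/C=C/[C@H](C)OC(=O)C/C=C(\C)I | intermediate
10 | trimethyl{[(1Z,3E)‑4‑iodo‑1‑{[(2S,3E)‑pent‑3‑en‑2‑yl]oxy}penta‑1,3‑dien‑1‑yl]oxy}silane | C/C=C/[C@H](C)O/C(O[Si](C)(C)C)=C/C=C(\C)I | intermediate (not isolated)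
11 | trimethylsilyl (2R,3R,4E)‑2‑[(1E)‑2‑iodoprop‑1‑en‑1‑yl]‑3‑methylhex‑4‑enoate | C[Si](C)(C)OC(=O)[C@@H](/C=C(C)/I)[C@@H](/C=C/C)C | intermediate (not isolated)
12 | (2R,3R,4E)‑2‑[(1E)‑2‑iodoprop‑1‑en‑1‑yl]‑3‑methylhex‑4‑enoic acid | OC(=O)[C@@H](/C=C(C)/I)[C@@H](/C=C/C)C | intermediate
13 | methacrolein (2‑methylprop‑2‑enal) | CC(=C)C=O | starting material
14 | (2R,3R,4E)‑2‑[(1E)‑2‑iodoprop‑1‑en‑1‑yl]‑3,5‑dimethyl‑6‑oxohex‑4‑enoic acid | OC(=O)[C@@H](/C=C(C)/I)[C@@H](/C=C(C)/C=O)C | intermediate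
15 | (2S)‑3‑bromo‑2‑methylpropan‑1‑ol | OC[C@H](C)CBr | starting material
16 | (2R)‑2‑methylhexan‑1‑ol | OC[C@H](C)CCCC | intermediate
17 | (2R)‑2‑methylhexanal | O=C[C@H](C)CCCC | intermediate
18 | (3R)‑3‑methylhept‑1‑yne | C#C[C@H](C)CCCC | intermediate
19 | chlorobis(cyclopentadienyl)[(1E,3R)‑3‑methylhept‑1‑en‑1‑yl]zirconium | CCCC[C@@H](C)/C=C/[Zr](Cl)(C1C=CC=C1)C1C=CC=C1 | intermediate (not isolated)
20 | methyl[(1E,3R)‑3‑methylhept‑1‑en‑1‑yl]zinc | CCCC[C@@H](C)/C=C/[Zn]C | intermediate (not isolated)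
21 | (2R,3R,4E,6RS,7E,9R)‑6‑hydroxy‑2‑[(1E)‑2‑iodoprop‑1‑en‑1‑yl]‑3,5,9‑trimethyltrideca‑4,7‑dienoic acid | OC(=O)[C@@H](/C=C(C)/I)[C@@H](/C=C(C)/C(O)/C=C/[C@H](C)CCCC)C | intermediate (not isolated)
22 | (3R,4S,5S)‑3‑[(1E)‑2‑iodoprop‑1‑en‑1‑yl]‑4‑methyl‑5‑[(2E,4E,6R)‑6‑methyldeca‑2,4‑dien‑2‑yl]oxolan‑2‑one | CCCC[C@@H](C)/C=C/C=C(\C)[C@H]1OC(=O)[C@@H](/C=C(C)/I)[C@@H]1C | intermediate
23 | acrolein (prop‑2‑enal) | C=CC=O | starting material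
24 | (2E,4E)‑4‑methyl‑5‑{(3S,4S,5S)‑4‑methyl‑5‑[(2E,4E,6R)‑6‑methyldeca‑2,4‑dien‑2‑yl]‑2‑oxooxolan‑3‑yl}penta‑2,4‑dienal | CCCC[C@@H](C)/C=C/C=C(\C)[C@H]1OC(=O)[C@@H](/C=C(C)/C=C/C=O)[C@@H]1C | intermediate
25 | (2S)‑but‑3‑yn‑2‑yl methanesulfonate | C[C@H](OS(C)(=O)=O)C#C | intermediate
26 | (M)‑buta‑1,2‑dien‑1‑yl(tributyl)stannane [(aR)] | C[C]([H])=[C@]=[C]([H])[Sn](CCCC)(CCCC)CCCC | intermediate
27 | (3S,4S,5S)‑3‑[(1E,3E,5S,6S)‑5‑hydroxy‑2,6‑dimethylocta‑1,3‑dien‑7‑yn‑1‑yl]‑4‑methyl‑5‑[(2E,4E,6R)‑6‑methyldeca‑2,4‑dien‑2‑yl]oxolan‑2‑one | CCCC[C@@H](C)/C=C/C=C(\C)[C@H]1OC(=O)[C@@H](/C=C(C)/C=C/[C@H](O)[C@@H](C)C#C)[C@@H]1C | intermediate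
28 | (3S,4S,5S)‑3‑[(1E,3E,5S,6R)‑5‑hydroxy‑2,6‑dimethyl‑7‑oxoocta‑1,3‑dien‑1‑yl]‑4‑methyl‑5‑[(2E,4E,6R)‑6‑methyldeca‑2,4‑dien‑2‑yl]oxolan‑2‑one | CCCC[C@@H](C)/C=C/C=C(\C)[C@H]1OC(=O)[C@@H](/C=C(C)/C=C/[C@H](O)[C@@H](C)C(C)=O)[C@@H]1C | target

## Step count and risks

Total step count: 17. Longest linear sequence: 10 steps (1, 2, 3, 6, 7, 8, 12, 13, 16, 17).

Steps most likely to fail:

Step 12. The zinc carboxylate may add to its own enal (oxa‑Michael), and the cationic ring closure can lose a proton to trienes or give some 4,5‑cis lactone. The fallback sets out from 12 (and uses 16) and comes back at 22. Acid 12 is epoxidised with mCPBA (CH2Cl2, 0 °C to rt) and the epoxy acid closes in the flask (5‑exo) to (3R,4S)‑5‑(1‑hydroxyethyl)‑3‑[(1E)‑2‑iodoprop‑1‑en‑1‑yl]‑4‑methyloxolan‑2‑one F1 as an isomer mixture. Dess–Martin oxidation followed by brief Et3N equilibration through the enolisable α‑acyloxy ketone funnels all isomers to the all‑trans (3R,4S,5S)‑5‑acetyl‑3‑[(1E)‑2‑iodoprop‑1‑en‑1‑yl]‑4‑methyloxolan‑2‑one F2. A Wittig reaction with Ph3P=CHCHO (toluene, 80 °C) gives (2E)‑3‑{(2S,3S,4R)‑4‑[(1E)‑2‑iodoprop‑1‑en‑1‑yl]‑3‑methyl‑5‑oxooxolan‑2‑yl}but‑2‑enal F3. Alcohol 16 is converted by Mitsunobu reaction with 1‑phenyl‑1H‑tetrazole‑5‑thiol (PPh3, DIAD) into 5‑{[(2R)‑2‑methylhexyl]sulfanyl}‑1‑phenyl‑1H‑tetrazole F4 and oxidised ((NH4)6Mo7O24, H2O2, EtOH) to 5‑{[(2R)‑2‑methylhexyl]sulfonyl}‑1‑phenyl‑1H‑tetrazole F5. Julia–Kocienski olefination of F3 with F5 (KN(SiMe3)2, THF, −78 °C) forms the (E)‑C8=C9 bond and gives 22.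

Step 16. The syn preference of BF3‑promoted allenylstannane additions is highest for α‑branched aldehydes and may be modest for this unbranched dienal. The fallback sets out from 22 and comes back at 27; it uses the reliably anti‑selective cyclic pathway on a small aldehyde and then inverts the carbinol. (2R)‑But‑3‑yn‑2‑ol is mesylated (MsCl, Et3N) to (2R)‑but‑3‑yn‑2‑yl methanesulfonate F6. Palladium‑catalysed zincation (Pd(OAc)2, PPh3, Et2Zn, THF, −20 °C) in the presence of (2E)‑3‑(4,4,5,5‑tetramethyl‑1,3,2‑dioxaborolan‑2‑yl)prop‑2‑enal gives, through the cyclic SE2′ transition state, the anti adduct (1E,3R,4S)‑4‑methyl‑1‑(4,4,5,5‑tetramethyl‑1,3,2‑dioxaborolan‑2‑yl)hex‑1‑en‑5‑yn‑3‑ol F7. Mitsunobu inversion (4‑nitrobenzoic acid, PPh3, DIAD) gives (1E,3S,4S)‑4‑methyl‑1‑(4,4,5,5‑tetramethyl‑1,3,2‑dioxaborolan‑2‑yl)hex‑1‑en‑5‑yn‑3‑yl 4‑nitrobenzoate F8, and methanolysis (K2CO3, MeOH, 0 °C) gives the syn alcohol (1E,3S,4S)‑4‑methyl‑1‑(4,4,5,5‑tetramethyl‑1,3,2‑dioxaborolan‑2‑yl)hex‑1‑en‑5‑yn‑3‑ol F9. Suzuki coupling of F9 with 22 (Pd(PPh3)4, TlOEt, THF/H2O, rt) gives 27.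

Step 17. The free homopropargylic hydroxyl can cyclise onto the gold‑activated alkyne (5‑endo), and the C5′–OH and C5–O bonds are acid‑labile. The fallback sets out from 27 and comes back at 28. Ruthenium‑catalysed Markovnikov hydrosilylation of 27 with benzyl(dimethyl)silane ([Cp*Ru(MeCN)3]PF6, acetone, 0 °C to rt) gives (3S,4S,5S)‑3‑[(1E,3E,5S,6R)‑7‑[benzyl(dimethyl)silyl]‑5‑hydroxy‑2,6‑dimethylocta‑1,3,7‑trien‑1‑yl]‑4‑methyl‑5‑[(2E,4E,6R)‑6‑methyldeca‑2,4‑dien‑2‑yl]oxolan‑2‑one F10. Tamao–Fleming oxidation (Bu4NF, THF; then H2O2, KHCO3, MeOH) converts the vinylsilane into the methyl ketone 28.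

## Further compounds

F1 | step 12 | (3R,4S)‑5‑(1‑hydroxyethyl)‑3‑[(1E)‑2‑iodoprop‑1‑en‑1‑yl]‑4‑methyloxolan‑2‑one (mixture at C5 and the carbinol carbon) | CC(O)C1OC(=O)[C@@H](/C=C(C)/I)[C@@H]1C
F2 | step 12 | (3R,4S,5S)‑5‑acetyl‑3‑[(1E)‑2‑iodoprop‑1‑en‑1‑yl]‑4‑methyloxolan‑2‑one | CC(=O)[C@H]1OC(=O)[C@@H](/C=C(C)/I)[C@@H]1C
F3 | step 12 | (2E)‑3‑{(2S,3S,4R)‑4‑[(1E)‑2‑iodoprop‑1‑en‑1‑yl]‑3‑methyl‑5‑oxooxolan‑2‑yl}but‑2‑enal | O=C/C=C(\C)[C@H]1OC(=O)[C@@H](/C=C(C)/I)[C@@H]1C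
F4 | step 12 | 5‑{[(2R)‑2‑methylhexyl]sulfanyl}‑1‑phenyl‑1H‑tetrazole | CCCC[C@@H](C)CSc1nnnn1-c1ccccc1
F5 | step 12 | 5‑{[(2R)‑2‑methylhexyl]sulfonyl}‑1‑phenyl‑1H‑tetrazole | CCCC[C@@H](C)CS(=O)(=O)c1nnnn1-c1ccccc1
F6 | step 16 | (2R)‑but‑3‑yn‑2‑yl methanesulfonate | C[C@@H](OS(C)(=O)=O)C#C
F7 | step 16 | (1E,3R,4S)‑4‑methyl‑1‑(4,4,5,5‑tetramethyl‑1,3,2‑dioxaborolan‑2‑yl)hex‑1‑en‑5‑yn‑3‑ol | CC1(C)OB(/C=C/[C@@H](O)[C@@H](C)C#C)OC1(C)C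
F8 | step 16 | (1E,3S,4S)‑4‑methyl‑1‑(4,4,5,5‑tetramethyl‑1,3,2‑dioxaborolan‑2‑yl)hex‑1‑en‑5‑yn‑3‑yl 4‑nitrobenzoate | CC1(C)OB(/C=C/[C@H](OC(=O)c2ccc(cc2)[N+](=O)[O-])[C@@H](C)C#C)OC1(C)C
F9 | step 16 | (1E,3S,4S)‑4‑methyl‑1‑(4,4,5,5‑tetramethyl‑1,3,2‑dioxaborolan‑2‑yl)hex‑1‑en‑5‑yn‑3‑ol | CC1(C)OB(/C=C/[C@H](O)[C@@H](C)C#C)OC1(C)C
F10 | step 17 | (3S,4S,5S)‑3‑[(1E,3E,5S,6R)‑7‑[benzyl(dimethyl)silyl]‑5‑hydroxy‑2,6‑dimethylocta‑1,3,7‑trien‑1‑yl]‑4‑methyl‑5‑[(2E,4E,6R)‑6‑methyldeca‑2,4‑dien‑2‑yl]oxolan‑2‑one | CCCC[C@@H](C)/C=C/C=C(\C)[C@H]1OC(=O)[C@@H](/C=C(C)/C=C/[C@H](O)[C@@H](C)C(=C)[Si](C)(C)Cc2ccccc2)[C@@H]1C
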